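**Retrosynthetic overview**
- The last step is a fourfold O-demethylation of the pentabromo tetramethyl ether 16.
- Going round the fully substituted ring B, the atoms read C–CH2, C–Br, C–Br, C–O, C–O, C–Br. The vicinal C–CH2/C–Br pair has a C–Br carbon on each outer side and the two C–O carbons opposite, so cutting the aryl–CH2 bond and that one C–Br bond leaves an aryne with a mirror plane through its triple bond (3,6-dibromo-4,5-dimethoxybenzyne 14). A benzylmagnesium plus a Br+ donor rebuilds both bonds with no regiochemical question.
- Ring A is the same 2,5-dibromo-3,4-dioxygenated ring with H where ring B has its third Br, so the benzyl Grignard 12 and the aryne precursor 9 both descend from one aldehyde, 6.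
- Aldehyde 6 comes from veratrole by twofold ortho-lithiation/silylation, bromodesilylation and formylation. No ring is formed: both benzene rings are veratrole rings, joined once, in step 9.

Key step: step 9

Remark: the target has no stereocentre or stereogenic axis; the single sp3 stereocentres met on the way (in 5, F3 and F6) are racemic and are removed again. TMP = 2,2,6,6-tetramethylpiperidin-1-yl.

**Step 1**
Reactants: 1 veratrole (1,2-dimethoxybenzene)
Product: 3 1,2-dimethoxy-3,6-bis(trimethylsilyl)benzene, via 3,6-dilithioveratrole 2 (not isolated)
Conditions: n-BuLi (3 equiv), TMEDA, Et2O–hexane, 0 °C to reflux; then Me3SiCl, 0 °C to rt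
Reagents that add atoms: chlorotrimethylsilane, C[Si](C)(C)Cl
Why: Directed ortho-metalation, in which each methoxy group directs lithium to its own free ortho position, should give the 3,6-dilithio compound, which is silylated; any monosilyl material can be put through the same lithiation–silylation once more.

**Step 2**
Reactants: 3 1,2-dimethoxy-3,6-bis(trimethylsilyl)benzene
Product: 4 1,4-dibromo-2,3-dimethoxybenzene (3,6-dibromoveratrole)
Conditions: Br2 (2.0 equiv), CH2Cl2, 0 °C, dark
Reagents that add atoms: bromine, BrBr
Why: Ipso-bromodesilylation, whose silicon-stabilised cationic intermediate forms faster than attack at a ring C–H, should put the two bromines exactly where the silyl groups stood, next to the methoxy groups, a pattern that direct bromination of veratrole does not give.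

**Step 3**
Reactants: 4 1,4-dibromo-2,3-dimethoxybenzene
Product: 6 2,5-dibromo-3,4-dimethoxybenzaldehyde, via α-chloro ether 5 (not isolated)
Conditions: Cl2CHOMe, TiCl4, CH2Cl2, 0 °C to rt; then ice, aq. HCl
Reagents that add atoms: dichloromethyl methyl ether, COC(Cl)Cl; water, O
Why: Rieche formylation should attack one of the two equivalent open positions, each para to a methoxy group, and stop after one substitution because the aryl(chloro)methyl ether deactivates the ring; hydrolysis on work-up then gives the aldehyde.

**Step 4**
Reactants: 6 2,5-dibromo-3,4-dimethoxybenzaldehyde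
Product: 8 2,5-dibromo-3,4-dimethoxyphenol, via aryl formate 7 (not isolated)
Conditions: mCPBA, CH2Cl2, reflux; then K2CO3, MeOH, rt
Reagents that add atoms: 3-chloroperoxybenzoic acid, O=C(OO)c1cccc(Cl)c1
Why: Baeyer–Villiger oxidation of an alkoxybenzaldehyde, in which the dimethoxyaryl group should migrate in preference to hydride in the Criegee adduct, gives the formate ester, and methanolysis frees the phenol.

**Step 5**
Reactants: 8 2,5-dibromo-3,4-dimethoxyphenol
Product: 9 2,5-dibromo-3,4-dimethoxyphenyl trifluoromethanesulfonate
Conditions: Tf2O, pyridine, CH2Cl2, 0 °C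
Reagents that add atoms: trifluoromethanesulfonic anhydride, O=S(=O)(OS(=O)(=O)C(F)(F)F)C(F)(F)F
Why: O-Sulfonylation of the phenol with triflic anhydride and an amine base is routine and installs the leaving group next to the only ring hydrogen.

**Step 6**
Reactants: 6 2,5-dibromo-3,4-dimethoxybenzaldehyde
Product: 10 (2,5-dibromo-3,4-dimethoxyphenyl)methanol
Conditions: NaBH4, MeOH–THF, 0 °C
Reagents that add atoms: none
Why: Hydride reduction of the aldehyde by NaBH4 leaves aryl bromides and methyl ethers untouched.

**Step 7**
Reactants: 10 (2,5-dibromo-3,4-dimethoxyphenyl)methanol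
Product: 11 1,4-dibromo-5-(chloromethyl)-2,3-dimethoxybenzene
Conditions: SOCl2, DMF (cat.), CH2Cl2, 0 °C to rt
Reagents that add atoms: thionyl chloride, O=S(Cl)Cl
Why: Deoxychlorination of a benzylic alcohol through its chlorosulfite should be clean, and the chloride is chosen over the bromide because it couples less during the magnesium insertion that follows.

**Step 8**
Reactants: 11 1,4-dibromo-5-(chloromethyl)-2,3-dimethoxybenzene
Product: 12 (2,5-dibromo-3,4-dimethoxybenzyl)magnesium chloride
Conditions: Mg turnings (excess, activated with BrCH2CH2Br), 2-MeTHF, 0 °C, slow addition of 11; titrated and used cold at once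
Reagents that add atoms: magnesium, [Mg]
Why: Grignard formation by insertion of magnesium into the benzylic C–Cl bond should outrun insertion into the two methoxy-flanked aryl C–Br bonds, and cold, dilute, slow addition in 2-MeTHF holds back Wurtz coupling; ortho-bromobenzyl Grignard reagents are known to be stable species.

**Step 9**
Reactants: 9 2,5-dibromo-3,4-dimethoxyphenyl trifluoromethanesulfonate; 12 (2,5-dibromo-3,4-dimethoxybenzyl)magnesium chloride
Product: 16 1,2,4-tribromo-3-[(2,5-dibromo-3,4-dimethoxyphenyl)methyl]-5,6-dimethoxybenzene, via magnesiated triflate 13 (not isolated), via aryne 14 (not isolated), via arylmagnesium adduct 15 (not isolated)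
Conditions: 12 (2.5 equiv), TMPMgCl·LiCl (1.05 equiv), THF–2-MeTHF, −78 to −30 °C; then BrCl2CCCl2Br (excess), −78 to 0 °C
Reagents that add atoms: 1,2-dibromo-1,1,2,2-tetrachloroethane, BrC(Cl)(Cl)C(Cl)(Cl)Br
Why: The hindered magnesium amide removes the only ring hydrogen of 9, acidified by the flanking triflate and bromine, and the resulting 13 expels triflate to give aryne 14 in the presence of the Grignard reagent. Benzylmagnesium 12 adds through its CH2 carbon to one aryne carbon and leaves arylmagnesium 15, whose C–Mg bond is then brominated by the Br+ donor, so the aryl–CH2 bond and the neighbouring aryl–Br bond are made in one flask. The closest known reaction type is the three-component coupling of an aryne, released from an ortho-magnesiated aryl sulfonate or triflate, with a Grignard reagent and an electrophile (aryne carbomagnesiation with electrophilic trapping). No ring is closed and no stereocentre is formed. Regioselectivity needs no control because 14 is C2v-symmetric and either aryne carbon gives the same adduct; what is needed is loss of triflate rather than of the neighbouring bromide from 13 and survival of the 2-bromoarylmagnesium 15, which the much better leaving group, the low temperature and a bromine quench carried out without delay should secure. The amine set free (TMPH) is too hindered to compete for the aryne, and the excess of 12 should keep 15 from adding to a second aryne.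

**Step 10**
Reactants: 16 1,2,4-tribromo-3-[(2,5-dibromo-3,4-dimethoxyphenyl)methyl]-5,6-dimethoxybenzene
Product: 17 3,4,6-tribromo-5-[(2,5-dibromo-3,4-dihydroxyphenyl)methyl]benzene-1,2-diol (target)
Conditions: BBr3 (excess), CH2Cl2, −78 °C to rt; then H2O
Reagents that add atoms: none
Why: Lewis-acid cleavage of aryl methyl ethers by BBr3 should remove all four methyl groups without touching the aryl bromides or the diarylmethane CH2.

**Compound list**
1 | veratrole (1,2-dimethoxybenzene) | COc1ccccc1OC | starting material
2 | 3,6-dilithioveratrole | [Li]c1ccc([Li])c(OC)c1OC | intermediate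
3 | 1,2-dimethoxy-3,6-bis(trimethylsilyl)benzene | COc1c([Si](C)(C)C)ccc([Si](C)(C)C)c1OC | intermediate
4 | 1,4-dibromo-2,3-dimethoxybenzene (3,6-dibromoveratrole) | COc1c(Br)ccc(Br)c1OC | intermediate
5 | 1,4-dibromo-5-[chloro(methoxy)methyl]-2,3-dimethoxybenzene, racemic | COC(Cl)c1cc(Br)c(OC)c(OC)c1Br | intermediate
6 | 2,5-dibromo-3,4-dimethoxybenzaldehyde | COc1c(Br)cc(C=O)c(Br)c1OC | intermediate
7 | 2,5-dibromo-3,4-dimethoxyphenyl formate | COc1c(Br)cc(OC=O)c(Br)c1OC | intermediate
8 | 2,5-dibromo-3,4-dimethoxyphenol | COc1c(Br)cc(O)c(Br)c1OC | intermediate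
9 | 2,5-dibromo-3,4-dimethoxyphenyl trifluoromethanesulfonate | COc1c(Br)cc(OS(=O)(=O)C(F)(F)F)c(Br)c1OC | intermediate
10 | (2,5-dibromo-3,4-dimethoxyphenyl)methanol | COc1c(Br)cc(CO)c(Br)c1OC | intermediate
11 | 1,4-dibromo-5-(chloromethyl)-2,3-dimethoxybenzene | COc1c(Br)cc(CCl)c(Br)c1OC | intermediate
12 | (2,5-dibromo-3,4-dimethoxybenzyl)magnesium chloride | COc1c(Br)cc(C[Mg]Cl)c(Br)c1OC | intermediate
13 | [3,6-dibromo-4,5-dimethoxy-2-(trifluoromethanesulfonyloxy)phenyl]magnesium chloride | COc1c(Br)c([Mg]Cl)c(OS(=O)(=O)C(F)(F)F)c(Br)c1OC | intermediate
14 | 3,6-dibromo-4,5-dimethoxybenzyne (3,6-dibromo-4,5-dimethoxy-1,2-didehydrobenzene) | COC1=C(Br)C#CC(Br)=C1OC | intermediate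
15 | {3,6-dibromo-2-[(2,5-dibromo-3,4-dimethoxyphenyl)methyl]-4,5-dimethoxyphenyl}magnesium chloride | COc1c(Br)cc(Cc2c(Br)c(OC)c(OC)c(Br)c2[Mg]Cl)c(Br)c1OC | intermediate
16 | 1,2,4-tribromo-3-[(2,5-dibromo-3,4-dimethoxyphenyl)methyl]-5,6-dimethoxybenzene | COc1c(Br)cc(Cc2c(Br)c(OC)c(OC)c(Br)c2Br)c(Br)c1OC | intermediate
17 | 3,4,6-tribromo-5-[(2,5-dibromo-3,4-dihydroxyphenyl)methyl]benzene-1,2-diol | Oc1c(Br)cc(Cc2c(Br)c(O)c(O)c(Br)c2Br)c(Br)c1O | target

**Step count**
Total steps: 10. Longest linear sequence: 8 steps (steps 1, 2, 3, 6, 7, 8, 9, 10). Steps 4 and 5 form the second branch from aldehyde 6 and join at step 9.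

**Steps most likely to fail**

1. Step 9. Several processes could divert it: loss of bromide in place of triflate from the magnesiated triflate, migration of the triflyl group to carbon (anionic thia-Fries), attack of the Grignard reagent at the sulfur of the triflate, or a second elimination from the 2-bromoarylmagnesium adduct before the bromine quench.
 Fallback, setting out from 4 and 6 and coming back at 16: monobromination of 4 (Br2, catalytic FeBr3, CH2Cl2) should give 1,2,5-tribromo-3,4-dimethoxybenzene F1. Its single ring hydrogen lies between two bromines and should be removed by LiN(i-Pr)2 (LDA) in THF at −78 °C to give 2,3,6-tribromo-4,5-dimethoxyphenyllithium F2. Addition of F2 to aldehyde 6 should give racemic (2,5-dibromo-3,4-dimethoxyphenyl)(2,3,6-tribromo-4,5-dimethoxyphenyl)methanol F3. Ionic hydrogenation of the doubly benzylic alcohol (Et3SiH, CF3CO2H, CH2Cl2) then removes the hydroxyl group and rejoins the route at 16.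

2. Step 8. Wurtz-type homocoupling of the benzylic chloride on the metal surface and competing insertion of magnesium into an aryl C–Br bond could leave too little benzylmagnesium for the aryne step.
 Fallback, setting out from 11 and 4 and coming back at 16, with no organometallic: Friedel–Crafts benzylation of 4 with chloride 11 (AlCl3, CH2Cl2, 0 °C), at a position para to a methoxy group, should give bis(2,5-dibromo-3,4-dimethoxyphenyl)methane F4. Electrophilic monobromination of one of its two equivalent ring C–H positions (one equivalent of Br2, catalytic FeBr3, dark), with chromatographic removal of unreacted and doubly brominated material, rejoins the route at 16.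

3. Step 3. Electrophilic substitution may be too slow on a ring that carries two bromines and two methoxy groups twisted out of conjugation, and the Lewis acid may cleave a methyl ether.
 Fallback, setting out from 4 and coming back at 6: deprotonation next to bromine with LiN(i-Pr)2 (THF, −78 °C, short contact time to hold back bromine migration) should give 2,5-dibromo-3,4-dimethoxyphenyllithium F5. Quenching with DMF gives the hemiaminal salt lithium (2,5-dibromo-3,4-dimethoxyphenyl)(dimethylamino)methanolate F6, and aqueous acid releases aldehyde 6.

**Further compounds**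
F1 | step 9 | 1,2,5-tribromo-3,4-dimethoxybenzene | COc1c(Br)cc(Br)c(Br)c1OC
F2 | step 9 | 2,3,6-tribromo-4,5-dimethoxyphenyllithium | COc1c(Br)c([Li])c(Br)c(Br)c1OC
F3 | step 9 | (2,5-dibromo-3,4-dimethoxyphenyl)(2,3,6-tribromo-4,5-dimethoxyphenyl)methanol, racemic | COc1c(Br)cc(C(O)c2c(Br)c(OC)c(OC)c(Br)c2Br)c(Br)c1OC
F4 | step 8 | bis(2,5-dibromo-3,4-dimethoxyphenyl)methane | COc1c(Br)cc(Cc2cc(Br)c(OC)c(OC)c2Br)c(Br)c1OC
F5 | step 3 | 2,5-dibromo-3,4-dimethoxyphenyllithium | COc1c(Br)cc([Li])c(Br)c1OC
F6 | step 3 | lithium (2,5-dibromo-3,4-dimethoxyphenyl)(dimethylamino)methanolate, racemic | COc1c(Br)cc(C(O[Li])N(C)C)c(Br)c1OC
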